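**Plan**

- Retrosynthesis: remove five MOM ethers; take the indenone C2=C3 bond back to an indanone and cut C2–C6' (ring C) as a ketone α-arylation; cut ring D at C1–C2 and C5–C6 as a [4+2] of a 3-aryloxypropiolate with the vinylketene acetal of methyl 3-methylbut-2-enoate; cut the C(sp)–O bond; cut the indanone at C1–C7a (Parham acylation), C3–CH2 (benzhydryl cation alkylation) and C3–ring B (aryllithium addition).
- Enabling feature: ring D is a salicylate (C1 CO2Me, C2 OH, C4 CH3) whose C6 bears the oxygen of the doubly ortho-substituted C1' of ring C. C1 and C6 are the two sp carbons of the ynoate and C2–C5 the four diene carbons, so the crowded ether oxygen is bonded to a linear carbon before ring D exists.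
- One aldehyde, 2-bromo-4-methoxy-6-(methoxymethoxy)benzaldehyde, serves rings A and C: Baeyer–Villiger oxidation turns its CHO into the ether oxygen of ring C and fixes the O/Br/OMOM pattern without any selective protection.
- Forward order: rings A, B and C are bought as arenes; ring D is built by the cycloaddition; the five-membered ring closes by Parham cyclisation; the halves are joined by α-arylation, then dehydrogenation and global deprotection.
- Stereochemistry: the target has no stereocentre; the ketal carbon of the cycloadduct and C2/C3 of the indanones are transient and racemic.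

Key step: step 7

Assumption: the stereocentres of 11, 18, 20, 21, 22 and 23 are formed without control and are all destroyed by steps 7 and 14, so these compounds are racemic (23 as either C2/C3 diastereomer, trans expected) and their SMILES carry no descriptors.
Assumption: the geometry of ketene acetal 10 does not matter for the cycloaddition; the 1Z isomer is drawn.

**Route**

Step 1
Reactants: 1 2-bromo-4,6-dimethoxybenzaldehyde
Product: 2 2-bromo-6-hydroxy-4-methoxybenzaldehyde
Conditions: BCl3 (1.2 equiv), CH2Cl2, −78 → 0 °C; then H2O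
Reagents that add atoms: none
Why: BCl3 chelates between the aldehyde oxygen and the ortho methoxy group, so only that ether should be cleaved (chelation-controlled Lewis acid demethylation) while the para methoxy group survives.

Step 2
Reactants: 2 2-bromo-6-hydroxy-4-methoxybenzaldehyde
Product: 3 2-bromo-4-methoxy-6-(methoxymethoxy)benzaldehyde
Conditions: MOMCl, i-Pr2NEt, CH2Cl2, 0 °C → rt
Reagents that add atoms: chloromethyl methyl ether, COCCl
Why: Williamson-type O-alkylation of the phenol with the reactive α-chloro ether gives an acetal ether that withstands peracid, bases, organolithiums and heat and is removed by acid at the end.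

Step 3
Reactants: 3 2-bromo-4-methoxy-6-(methoxymethoxy)benzaldehyde
Product: 5 2-bromo-4-methoxy-6-(methoxymethoxy)phenol, via aryl formate 4 (not isolated)
Conditions: mCPBA, CH2Cl2, 0 °C → rt; aq. NaHCO3 wash, evaporate; then K2CO3 (cat.), MeOH, rt
Reagents that add atoms: 3-chloroperbenzoic acid, O=C(OO)c1cccc(Cl)c1
Why: In this Baeyer–Villiger (Dakin-type) oxidation the aryl group, activated by ortho and para oxygen donors, migrates to give formate 4, which methanol cleaves; the new hydroxyl therefore sits unambiguously between Br and OMOM.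

Step 4
Reactants: 6 methyl prop-2-ynoate (methyl propiolate)
Product: 7 methyl 3-bromoprop-2-ynoate
Conditions: NBS, AgNO3 (cat.), acetone, rt
Reagents that add atoms: N-bromosuccinimide, O=C1CCC(=O)N1Br
Why: Silver-catalysed bromination of a terminal alkyne with NBS is the standard preparation of 1-bromoalkynes and of this ester in particular.

Step 5
Reactants: 5 2-bromo-4-methoxy-6-(methoxymethoxy)phenol; 7 methyl 3-bromoprop-2-ynoate
Product: 8 methyl 3-[2-bromo-4-methoxy-6-(methoxymethoxy)phenoxy]prop-2-ynoate
Conditions: 5, NaH (1.0 equiv), THF, 0 °C; then transfer into 7 (1.5 equiv), THF, −78 → −20 °C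
Reagents that add atoms: none
Why: Proposed new method: the sodium phenoxide of 5 should add to the bromine-bearing β-carbon of ynoate 7 and the allenolate so formed should expel bromide (addition–elimination, that is nucleophilic substitution at an acetylenic carbon); the closest known reaction type is the displacement of halide from acceptor-substituted 1-haloalkynes by thiolates and nitrogen nucleophiles, and the aprotic medium, the inverse addition to excess 7 at low temperature and the two ortho substituents of the phenoxide should suppress a second addition to 8.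

Step 6
Reactants: 9 methyl 3-methylbut-2-enoate
Product: 10 (1Z)-1-methoxy-3-methyl-1-(trimethylsilyloxy)buta-1,3-diene
Conditions: LiN(i-Pr)2, THF, −78 °C; then Me3SiCl, −78 °C → rt; distil
Reagents that add atoms: chlorotrimethylsilane, C[Si](C)(C)Cl
Why: Kinetic γ-deprotonation of the senecioate gives the extended enolate, which silylates on oxygen to the vinylketene acetal (O-silylation of an ester dienolate).

Step 7
Reactants: 8 methyl 3-[2-bromo-4-methoxy-6-(methoxymethoxy)phenoxy]prop-2-ynoate; 10 (1Z)-1-methoxy-3-methyl-1-(trimethylsilyloxy)buta-1,3-diene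
Product: 13 methyl 2-[2-bromo-4-methoxy-6-(methoxymethoxy)phenoxy]-6-hydroxy-4-methylbenzoate, via cyclohexadiene ketal 11 (not isolated), via aryl silyl ether 12 (not isolated)
Conditions: 10 (3 equiv), PhMe, 100 °C, sealed tube; then K2CO3 (cat.), MeOH, 0 °C
Reagents that add atoms: none
Why: Proposed new method: the CH2 terminus of vinylketene acetal 10, its most nucleophilic carbon, should bond to the oxygen-bearing β-carbon of ynoate 8 and the ketene acetal carbon to the α-carbon in a concerted but asynchronous [4+2] cycloaddition (in the stepwise limit a vinylogous Mukaiyama–Michael addition followed by 6-exo-trig collapse of the allenolate onto the silyloxycarbenium ion), so that ring D closes as a six-membered carbocycle by cycloaddition across the alkyne. The closest known reaction type is the Diels–Alder reaction and aromatisation of 1-alkoxy-1-silyloxybuta-1,3-dienes with propiolates and acetylenedicarboxylates to salicylates; a 3-aryloxypropiolate has not been used as the 2π partner. Cyclohexa-1,4-diene 11 should lose methanol by 1,4-elimination on heating, driven by aromatisation, and catalytic carbonate in methanol then cleaves aryl silyl ether 12 to the ester-chelated phenol. The only stereocentre formed, the ketal carbon of 11, disappears on aromatisation, so nothing has to be controlled. The step needs one regiochemistry, methyl para and hydroxyl ortho to the ester, and both polarisations secure it: the β-carbon of 8 is the Michael terminus of the ester and carries the σ-withdrawing aryloxy group, and the CH2 end of 10 is the γ-carbon of a dienolate. It also needs ring closure to outrun loss of aryloxide from a zwitterionic adduct, which a non-polar solvent and the proximity of the two ion-pair termini should favour.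

Step 8
Reactants: 13 methyl 2-[2-bromo-4-methoxy-6-(methoxymethoxy)phenoxy]-6-hydroxy-4-methylbenzoate
Product: 14 methyl 2-[2-bromo-4-methoxy-6-(methoxymethoxy)phenoxy]-6-(methoxymethoxy)-4-methylbenzoate
Conditions: NaH, MOMCl, DMF, 0 °C
Reagents that add atoms: chloromethyl methyl ether, COCCl
Why: Deprotonation of the chelated salicylate hydroxyl and Williamson etherification remove the acidic proton before the base-mediated enolate arylation and the quinone oxidation.

Step 9
Reactants: 15 5-methylbenzene-1,3-diol (orcinol)
Product: 16 1,3-bis(methoxymethoxy)-5-methylbenzene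
Conditions: MOMCl (2.4 equiv), i-Pr2NEt, CH2Cl2, 0 °C → rt
Reagents that add atoms: chloromethyl methyl ether, COCCl
Why: Double Williamson-type etherification installs the two acetal ethers that will direct the lithiation of ring B.

Step 10
Reactants: 16 1,3-bis(methoxymethoxy)-5-methylbenzene; 3 2-bromo-4-methoxy-6-(methoxymethoxy)benzaldehyde
Product: 18 [2-bromo-4-methoxy-6-(methoxymethoxy)phenyl][2,6-bis(methoxymethoxy)-4-methylphenyl]methanol, via aryllithium 17 (not isolated)
Conditions: 16, n-BuLi (0.95 equiv), THF, 0 °C; then 3, −78 → 0 °C; then H2O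
Reagents that add atoms: none
Why: The two MOM ethers direct lithiation to the carbon between them (directed ortho-metalation), and with no butyllithium left the aryllithium should add to the aldehyde faster than it exchanges with the aryl bromide (1,2-addition).

Step 11
Reactants: 18 [2-bromo-4-methoxy-6-(methoxymethoxy)phenyl][2,6-bis(methoxymethoxy)-4-methylphenyl]methanol; 19 1-(tert-butyldimethylsilyloxy)-1-methoxyethene
Product: 20 methyl 3-[2-bromo-4-methoxy-6-(methoxymethoxy)phenyl]-3-[2,6-bis(methoxymethoxy)-4-methylphenyl]propanoate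
Conditions: 19 (2 equiv), InCl3 (10 mol %), CH2Cl2, −40 → 0 °C
Reagents that add atoms: none
Why: The doubly benzylic alcohol ionises readily to a benzhydryl cation stabilised by five oxygen donors, which the ketene silyl acetal should capture at carbon (Lewis acid-catalysed SN1 substitution, Mukaiyama-type alkylation) under conditions mild enough for the MOM ethers.

Step 12
Reactants: 20 methyl 3-[2-bromo-4-methoxy-6-(methoxymethoxy)phenyl]-3-[2,6-bis(methoxymethoxy)-4-methylphenyl]propanoate
Product: 22 3-[2,6-bis(methoxymethoxy)-4-methylphenyl]-6-methoxy-4-(methoxymethoxy)-2,3-dihydro-1H-inden-1-one, via aryllithium 21 (not isolated)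
Conditions: t-BuLi (2.05 equiv), THF, −78 °C; then H2O
Reagents that add atoms: none
Why: Bromine–lithium exchange with t-BuLi is faster than attack on the ester, and the aryllithium should acylate itself on the ester in a 5-exo-trig closure (Parham cyclisation) to give the indanone.

Step 13
Reactants: 22 3-[2,6-bis(methoxymethoxy)-4-methylphenyl]-6-methoxy-4-(methoxymethoxy)-2,3-dihydro-1H-inden-1-one; 14 methyl 2-[2-bromo-4-methoxy-6-(methoxymethoxy)phenoxy]-6-(methoxymethoxy)-4-methylbenzoate
Product: 23 methyl 2-{2-[3-[2,6-bis(methoxymethoxy)-4-methylphenyl]-6-methoxy-4-(methoxymethoxy)-1-oxo-2,3-dihydro-1H-inden-2-yl]-4-methoxy-6-(methoxymethoxy)phenoxy}-6-(methoxymethoxy)-4-methylbenzoate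
Conditions: Pd2(dba)3 (2.5 mol %), XPhos (10 mol %), NaOt-Bu, PhMe, 80 °C, degassed
Reagents that add atoms: none
Why: Palladium-catalysed α-arylation of a ketone enolate (Buchwald–Hartwig type), established for 3-arylindan-1-ones, should form the C2–aryl bond at the only enolisable position, and the 2,6-disubstituted benzoate of ring D has no α-hydrogen and resists tert-butoxide.

Step 14
Reactants: 23 methyl 2-{2-[3-[2,6-bis(methoxymethoxy)-4-methylphenyl]-6-methoxy-4-(methoxymethoxy)-1-oxo-2,3-dihydro-1H-inden-2-yl]-4-methoxy-6-(methoxymethoxy)phenoxy}-6-(methoxymethoxy)-4-methylbenzoate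
Product: 24 methyl 2-{2-[3-[2,6-bis(methoxymethoxy)-4-methylphenyl]-6-methoxy-4-(methoxymethoxy)-1-oxo-1H-inden-2-yl]-4-methoxy-6-(methoxymethoxy)phenoxy}-6-(methoxymethoxy)-4-methylbenzoate
Conditions: DDQ (1.2 equiv), 1,4-dioxane, 90 °C
Reagents that add atoms: none
Why: DDQ should abstract hydride from C3, which is doubly benzylic and flanked by two oxygenated rings, and loss of the C2 proton gives the fully conjugated indenone (quinone dehydrogenation of a ketone to an enone), erasing both stereocentres.

Step 15
Reactants: 24 methyl 2-{2-[3-[2,6-bis(methoxymethoxy)-4-methylphenyl]-6-methoxy-4-(methoxymethoxy)-1-oxo-1H-inden-2-yl]-4-methoxy-6-(methoxymethoxy)phenoxy}-6-(methoxymethoxy)-4-methylbenzoate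
Product: 25 Ascomindone B, methyl 2-{2-[3-(2,6-dihydroxy-4-methylphenyl)-4-hydroxy-6-methoxy-1-oxo-1H-inden-2-yl]-6-hydroxy-4-methoxyphenoxy}-6-hydroxy-4-methylbenzoate
Conditions: HCl (3 M aq., cat.), MeOH, 50 °C
Reagents that add atoms: none
Why: Acid-catalysed acetal exchange with methanol should remove all five MOM groups, while the aryl methyl ethers, the methyl ester (transesterification in methanol is degenerate) and the indenone are inert.

**Compound list**

1 | 2-bromo-4,6-dimethoxybenzaldehyde | COc1cc(Br)c(C=O)c(OC)c1 | starting material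
2 | 2-bromo-6-hydroxy-4-methoxybenzaldehyde | COc1cc(O)c(C=O)c(Br)c1 | intermediate
3 | 2-bromo-4-methoxy-6-(methoxymethoxy)benzaldehyde | COCOc1cc(OC)cc(Br)c1C=O | intermediate
4 | 2-bromo-4-methoxy-6-(methoxymethoxy)phenyl formate | COCOc1cc(OC)cc(Br)c1OC=O | intermediate
5 | 2-bromo-4-methoxy-6-(methoxymethoxy)phenol | COCOc1cc(OC)cc(Br)c1O | intermediate
6 | methyl prop-2-ynoate | C#CC(=O)OC | starting material
7 | methyl 3-bromoprop-2-ynoate | BrC#CC(=O)OC | intermediate
8 | methyl 3-[2-bromo-4-methoxy-6-(methoxymethoxy)phenoxy]prop-2-ynoate | COC(=O)C#COc1c(OCOC)cc(OC)cc1Br | intermediate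
9 | methyl 3-methylbut-2-enoate | COC(=O)C=C(C)C | starting material
10 | (1Z)-1-methoxy-3-methyl-1-(trimethylsilyloxy)buta-1,3-diene | CO/C(O[Si](C)(C)C)=C/C(C)=C | intermediate
11 | methyl 2-[2-bromo-4-methoxy-6-(methoxymethoxy)phenoxy]-6-methoxy-4-methyl-6-(trimethylsilyloxy)cyclohexa-1,4-diene-1-carboxylate (racemic) | COC(=O)C1=C(Oc2c(OCOC)cc(OC)cc2Br)CC(C)=CC1(OC)O[Si](C)(C)C | intermediate
12 | methyl 2-[2-bromo-4-methoxy-6-(methoxymethoxy)phenoxy]-4-methyl-6-(trimethylsilyloxy)benzoate | COC(=O)c1c(O[Si](C)(C)C)cc(C)cc1Oc1c(OCOC)cc(OC)cc1Br | intermediate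
13 | methyl 2-[2-bromo-4-methoxy-6-(methoxymethoxy)phenoxy]-6-hydroxy-4-methylbenzoate | COC(=O)c1c(O)cc(C)cc1Oc1c(OCOC)cc(OC)cc1Br | intermediate
14 | methyl 2-[2-bromo-4-methoxy-6-(methoxymethoxy)phenoxy]-6-(methoxymethoxy)-4-methylbenzoate | COC(=O)c1c(OCOC)cc(C)cc1Oc1c(OCOC)cc(OC)cc1Br | intermediate
15 | 5-methylbenzene-1,3-diol (orcinol) | Cc1cc(O)cc(O)c1 | starting material
16 | 1,3-bis(methoxymethoxy)-5-methylbenzene | COCOc1cc(C)cc(OCOC)c1 | intermediate
17 | [2,6-bis(methoxymethoxy)-4-methylphenyl]lithium | COCOc1cc(C)cc(OCOC)c1[Li] | intermediate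
18 | [2-bromo-4-methoxy-6-(methoxymethoxy)phenyl][2,6-bis(methoxymethoxy)-4-methylphenyl]methanol (racemic) | COCOc1cc(C)cc(OCOC)c1C(O)c1c(Br)cc(OC)cc1OCOC | intermediate
19 | 1-(tert-butyldimethylsilyloxy)-1-methoxyethene | C=C(OC)O[Si](C)(C)C(C)(C)C | starting material
20 | methyl 3-[2-bromo-4-methoxy-6-(methoxymethoxy)phenyl]-3-[2,6-bis(methoxymethoxy)-4-methylphenyl]propanoate (racemic) | COC(=O)CC(c1c(Br)cc(OC)cc1OCOC)c1c(OCOC)cc(C)cc1OCOC | intermediate
21 | methyl 3-[2-lithio-4-methoxy-6-(methoxymethoxy)phenyl]-3-[2,6-bis(methoxymethoxy)-4-methylphenyl]propanoate (racemic) | COC(=O)CC(c1c([Li])cc(OC)cc1OCOC)c1c(OCOC)cc(C)cc1OCOC | intermediate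
22 | 3-[2,6-bis(methoxymethoxy)-4-methylphenyl]-6-methoxy-4-(methoxymethoxy)-2,3-dihydro-1H-inden-1-one (racemic) | COCOc1cc(C)cc(OCOC)c1C1CC(=O)c2cc(OC)cc(OCOC)c21 | intermediate
23 | methyl 2-{2-[3-[2,6-bis(methoxymethoxy)-4-methylphenyl]-6-methoxy-4-(methoxymethoxy)-1-oxo-2,3-dihydro-1H-inden-2-yl]-4-methoxy-6-(methoxymethoxy)phenoxy}-6-(methoxymethoxy)-4-methylbenzoate (racemic, trans expected) | COCOc1cc(C)cc(Oc2c(OCOC)cc(OC)cc2C2C(=O)c3cc(OC)cc(OCOC)c3C2c2c(OCOC)cc(C)cc2OCOC)c1C(=O)OC | intermediate
24 | methyl 2-{2-[3-[2,6-bis(methoxymethoxy)-4-methylphenyl]-6-methoxy-4-(methoxymethoxy)-1-oxo-1H-inden-2-yl]-4-methoxy-6-(methoxymethoxy)phenoxy}-6-(methoxymethoxy)-4-methylbenzoate | COCOc1cc(C)cc(Oc2c(OCOC)cc(OC)cc2C2=C(c3c(OCOC)cc(C)cc3OCOC)c3c(OCOC)cc(OC)cc3C2=O)c1C(=O)OC | intermediate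
25 | Ascomindone B | COC(=O)c1c(O)cc(C)cc1Oc1c(O)cc(OC)cc1C1=C(c2c(O)cc(C)cc2O)c2c(O)cc(OC)cc2C1=O | target

**Count**

Total steps: 15. Longest linear sequence: 9 steps (steps 1, 2, 3, 5, 7, 8, 13, 14, 15).

**Steps most likely to fail**

Step 5 (proposed method). The phenoxide may add twice, the first adduct may be protonated before bromide leaves, or bromoalkyne 7 may oligomerise under basic conditions. The fallback sets out from phenol 5 and bromoalkyne 7 and comes back at 8. The two would be combined under protic, weakly basic conditions (K2CO3 0.2 equiv, acetone, 0 °C), so that the conjugate adduct is deliberately protonated and isolated as methyl 3-bromo-3-[2-bromo-4-methoxy-6-(methoxymethoxy)phenoxy]prop-2-enoate F1 (oxa-Michael addition of a phenol to an ynoate). A separate dehydrobromination with KOt-Bu in THF at −78 °C, the classical passage from a β-halo enol ether to an ynol ether, would then give 8.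

Step 7 (proposed method). The push–pull alkyne may be too unreactive, so that the diene decomposes on prolonged heating, or a zwitterionic first adduct may fragment by loss of aryloxide before the ring closes. The fallback sets out from phenol 5 and comes back at 13; it makes the diaryl ether on a preformed ring D by nucleophilic aromatic substitution. Phenol 5 and methyl 2,6-difluoro-4-methylbenzoate (assumed purchasable; Cs2CO3, DMSO, 100 °C) should give methyl 2-[2-bromo-4-methoxy-6-(methoxymethoxy)phenoxy]-6-fluoro-4-methylbenzoate F2, the fluorine ortho to the ester being displaced. The second fluorine would then be exchanged for hydroxyl with the hydroxide surrogate 2-(methylsulfonyl)ethanol and NaH in DMF, through methyl 2-[2-bromo-4-methoxy-6-(methoxymethoxy)phenoxy]-4-methyl-6-[2-(methylsulfonyl)ethoxy]benzoate F3 (not isolated), which loses ethenyl methyl sulfone by E1cB elimination to give 13.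

Step 13. Enolate binding and reductive elimination at a centre flanked by two ortho-substituted arenes may be slow, so that reduction of the bromide or oxidation of the enolate takes over. The fallback sets out from indanone 22 and bromide 14 and comes back at indenone 24, so step 14 is not needed. It forms the same bond by Suzuki coupling at the indenone oxidation level. Oxidation of 22 with SeO2 in dioxane at 80 °C should give the 1,2-dione as its enol, 3-[2,6-bis(methoxymethoxy)-4-methylphenyl]-2-hydroxy-6-methoxy-4-(methoxymethoxy)-1H-inden-1-one F4. Tf2O and pyridine would convert it into 3-[2,6-bis(methoxymethoxy)-4-methylphenyl]-6-methoxy-4-(methoxymethoxy)-1-oxo-1H-inden-2-yl trifluoromethanesulfonate F5. Bromide 14 would be borylated (B2pin2, Pd(dppf)Cl2, KOAc, dioxane, 90 °C) to methyl 2-[4-methoxy-2-(methoxymethoxy)-6-(4,4,5,5-tetramethyl-1,3,2-dioxaborolan-2-yl)phenoxy]-6-(methoxymethoxy)-4-methylbenzoate F6. Coupling of F5 with F6 (Pd(OAc)2, SPhos, K3PO4, PhMe/H2O, 80 °C) should give 24.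

**Further compounds**

F1 | step 5 | methyl 3-bromo-3-[2-bromo-4-methoxy-6-(methoxymethoxy)phenoxy]prop-2-enoate (E/Z mixture) | COC(=O)C=C(Br)Oc1c(OCOC)cc(OC)cc1Br
F2 | step 7 | methyl 2-[2-bromo-4-methoxy-6-(methoxymethoxy)phenoxy]-6-fluoro-4-methylbenzoate | COC(=O)c1c(F)cc(C)cc1Oc1c(OCOC)cc(OC)cc1Br
F3 | step 7 | methyl 2-[2-bromo-4-methoxy-6-(methoxymethoxy)phenoxy]-4-methyl-6-[2-(methylsulfonyl)ethoxy]benzoate | COC(=O)c1c(OCCS(C)(=O)=O)cc(C)cc1Oc1c(OCOC)cc(OC)cc1Br
F4 | step 13 | 3-[2,6-bis(methoxymethoxy)-4-methylphenyl]-2-hydroxy-6-methoxy-4-(methoxymethoxy)-1H-inden-1-one | COCOc1cc(C)cc(OCOC)c1C1=C(O)C(=O)c2cc(OC)cc(OCOC)c21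
F5 | step 13 | 3-[2,6-bis(methoxymethoxy)-4-methylphenyl]-6-methoxy-4-(methoxymethoxy)-1-oxo-1H-inden-2-yl trifluoromethanesulfonate | COCOc1cc(C)cc(OCOC)c1C1=C(OS(=O)(=O)C(F)(F)F)C(=O)c2cc(OC)cc(OCOC)c21
F6 | step 13 | methyl 2-[4-methoxy-2-(methoxymethoxy)-6-(4,4,5,5-tetramethyl-1,3,2-dioxaborolan-2-yl)phenoxy]-6-(methoxymethoxy)-4-methylbenzoate | COCOc1cc(C)cc(Oc2c(OCOC)cc(OC)cc2B2OC(C)(C)C(C)(C)O2)c1C(=O)OC
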